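**Retrosynthetic overview**
1. Target 13 ⇐ 12 by hydrolysis of the side-chain ethyl ester only.
2. Tropone ring of 12 ⇐ photochemical insertion of one CH (from CH2I2) into the phenol ring of spiro-dihydrobenzofuran 10; this ring expansion forms the last ring.
3. Spiro-dihydrofuran of 10 (one C–C and one C–O bond) ⇐ anodic [3+2] union of atraric acid 9 with exocyclic alkene 8; this sets the spiro centre.
4. Alkene 8 ⇐ (S)-carvone 1 by α'-methylation, α'-alkenylation (quaternary centre), hydration, hydrogenation (CH–CH3 centre) and methylenation.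
5. Ring order: cyclohexane bought in 1, benzene ring bought in 9, then the dihydrofuran, then benzene to tropone.

Assumption: drimane-style locants are used in the explanations for the cyclohexane unit (C-5 = CH bearing the hydroxypropyl group, C-8 = CH–CH3, C-9 = spiro carbon, C-10 = quaternary carbon, C-11 = CH2 of the dihydrofuran); 1, 9 and ethyl (Z)-3-iodoacrylate are taken as commercial.

Step 1
Reactants: 1 (S)-(+)-carvone
Product: 3 (5S)-6-methylcarvone (C-6 epimers), via lithium dienolate of carvone 2 (not isolated)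
Conditions: LiN(iPr)2 (LDA), THF, −78 °C; MeI, −78 to 0 °C
Reagents that add atoms: iodomethane, CI
Why: Kinetic α'-deprotonation of the enone and SN2 methylation of the cross-conjugated lithium dienolate (enolate alkylation) is the standard route to 6-methylcarvone; the new C-6 centre forms as an epimer mixture that is erased in step 2, and the carvone stereocentre is untouched.

Step 2
Reactants: 3 (5S)-6-methylcarvone
Product: 5 ethyl (2Z)-3-[(1R,6R)-1,3-dimethyl-2-oxo-6-(prop-1-en-2-yl)cyclohex-3-en-1-yl]prop-2-enoate, via lithium dienolate of 6-methylcarvone 4 (not isolated)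
Conditions: LiN(iPr)2 (LDA), THF, −78 °C; ethyl (Z)-3-iodoacrylate, −78 to −40 °C
Reagents that add atoms: ethyl (Z)-3-iodoacrylate, CCOC(=O)/C=C\I
Why: The tetrasubstituted dienolate undergoes conjugate addition–elimination (enolate alkenylation) on the face opposite the neighbouring isopropenyl group, which sets the quaternary C-10 centre with the three-carbon chain trans to isopropenyl, and the immediate loss of iodide from the adduct leaves no ester enolate that could add a second time to the enone.

Step 3
Reactants: 5 enone with isopropenyl group and (Z)-enoate chain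
Product: 6 ethyl (2Z)-3-[(1R,6S)-6-(2-hydroxypropan-2-yl)-1,3-dimethyl-2-oxocyclohex-3-en-1-yl]prop-2-enoate
Conditions: Co(acac)2 (20 mol %), PhSiH3, O2 (1 atm), THF, 0 °C to rt
Reagents that add atoms: dioxygen, O=O
Why: Mukaiyama hydration (cobalt-hydride hydrogen-atom transfer, then trapping by oxygen) gives the Markovnikov tertiary alcohol at the electron-rich 1,1-disubstituted alkene, while the electron-poor enone and enoate C=C bonds react much more slowly; no stereocentre is touched.

Step 4
Reactants: 6 hydroxy enone with (Z)-enoate chain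
Product: 7 ethyl 3-[(1R,3R,6S)-6-(2-hydroxypropan-2-yl)-1,3-dimethyl-2-oxocyclohexyl]propanoate
Conditions: H2 (1 atm), Pd/C, EtOAc, rt
Reagents that add atoms: none
Why: Heterogeneous catalytic hydrogenation saturates the enoate and the ring enone C=C, and hydrogen should add to the enone face opposite the pseudoaxial C-10 methyl group (the face that carries the side chain), which puts the new C-8 methyl cis to the C-10 methyl as the kinetic product.

Step 5
Reactants: 7 saturated keto ester
Product: 8 ethyl 3-[(1R,3R,6S)-6-(2-hydroxypropan-2-yl)-1,3-dimethyl-2-methylidenecyclohexyl]propanoate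
Conditions: Zn, CH2Br2, TiCl4 (reagent pre-formed in THF), CH2Cl2, 0 °C to rt
Reagents that add atoms: dibromomethane, BrCBr
Why: Lombardo methylenation (titanium–zinc methylene transfer) is non-basic, tolerates esters and free hydroxyl groups and works on hindered ketones with an epimerisable α-centre, so the less stable C-8 configuration is kept.

Step 6
Reactants: 8 exocyclic alkene; 9 atraric acid (methyl 2,4-dihydroxy-3,6-dimethylbenzoate)
Product: 10 methyl (2S,2'R,3'S,6'R)-2'-(3-ethoxy-3-oxopropyl)-6-hydroxy-3'-(2-hydroxypropan-2-yl)-2',4,6',7-tetramethyl-3H-spiro[1-benzofuran-2,1'-cyclohexane]-5-carboxylate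
Conditions: undivided cell, carbon-felt anode, Pt cathode, LiClO4 (1 M) in MeNO2, AcOH, constant current (about 2.2 F/mol of 8), rt; 9 in excess (4 equiv)
Reagents that add atoms: none
Why: In this anodic phenol–alkene [3+2] cycloaddition (known for electron-rich phenols with unactivated alkenes) the anodically formed phenoxonium ion of 9 is attacked by the alkene CH2 at the only unsubstituted ring position (ortho to the 4-OH), and that oxygen then closes onto the tertiary C-9 cation from the face anti to the two axial methyl groups, which sets the spiro centre with O trans and CH2 cis to both methyls.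

Step 7
Reactants: 10 spiro-dihydrobenzofuran phenol
Product: 12 methyl (2S,2'R,3'S,6'R)-2'-(3-ethoxy-3-oxopropyl)-3'-(2-hydroxypropan-2-yl)-2',5,6',8-tetramethyl-7-oxo-3,7-dihydrospiro[cyclohepta[b]furan-2,1'-cyclohexane]-6-carboxylate, via para-iodomethyl dienone 11 (not isolated)
Conditions: CH2I2 (3 equiv), Cs2CO3 (3 equiv), Ir(ppy)3 (1 mol %), degassed MeCN, 456 nm LEDs, rt
Reagents that add atoms: diiodomethane, ICI
Why: Proposed new method: a photoredox one-carbon ring expansion of a phenol to a tropone, in which excited Ir(ppy)3 reduces CH2I2 to the iodomethyl radical, the oxidised catalyst converts the phenolate of 10 into a persistent 2,4,6-trisubstituted phenoxyl radical, and cross-coupling at the para carbon (highest spin density, tied-back substituent) gives dienone 11; a second catalytic cycle then reduces the neopentyl C–I bond of 11, the primary radical adds 3-exo to the ring carbon of the C(CH3)=C(CO2Me)–C=O unit (polarity-matched, gives a 1,3-dicarbonyl-stabilised radical) and not to the alkoxy-substituted ring carbon, the norcaradiene-type cyclopropylcarbinyl radical opens at the ring-fusion bond, and oxidation by the catalyst with loss of a proton gives the aromatic tropone, so the CH is inserted exactly between the carbon bearing C-11 and the C-methyl carbon and no stereocentre is touched; the closest known reaction types are the tin-hydride radical ring expansion of 4-(dichloromethyl)cyclohexa-2,5-dienones to tropones, the Dowd–Beckwith ring expansion, and the para coupling of hindered phenoxyl radicals with alkyl radicals.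

Step 8
Reactants: 12 tropone diester
Product: 13 CNP0448476.4, 3-[(2S,2'R,3'S,6'R)-3'-(2-hydroxypropan-2-yl)-6-(methoxycarbonyl)-2',5,6',8-tetramethyl-7-oxo-3,7-dihydrospiro[cyclohepta[b]furan-2,1'-cyclohexan]-2'-yl]propanoic acid
Conditions: LiOH·H2O (1.5 equiv), THF/H2O, 0 °C; then 1 M HCl to pH 3
Reagents that add atoms: lithium hydroxide, [Li+].[OH-]
Why: Saponification occurs at the unhindered primary ethyl ester, because the methyl ester on the tropone is flanked by the ring carbonyl and a C-methyl carbon and is hydrolysed much more slowly; no stereocentre is affected.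

**Compound list**
1 | (S)-(+)-carvone, (5S)-2-methyl-5-(prop-1-en-2-yl)cyclohex-2-en-1-one | CC1=CC[C@@H](CC1=O)C(C)=C | starting material
2 | lithium dienolate of carvone (O–C1=C6 cross-conjugated enolate, stereocentre as in 1) | [Li+].[O-]C1=C[C@@H](C(C)=C)CC=C1C | intermediate
3 | (5S)-6-methylcarvone, (5S,6RS)-2,6-dimethyl-5-(prop-1-en-2-yl)cyclohex-2-en-1-one (C-6 epimers) | CC1=CC[C@H](C(C)=C)C(C)C1=O | intermediate
4 | lithium dienolate of 6-methylcarvone (O–C1=C6 tetrasubstituted enolate, stereocentre as in 1) | [Li+].[O-]C1=C(C)[C@@H](C(C)=C)CC=C1C | intermediate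
5 | ethyl (2Z)-3-[(1R,6R)-1,3-dimethyl-2-oxo-6-(prop-1-en-2-yl)cyclohex-3-en-1-yl]prop-2-enoate (chain trans to isopropenyl) | O=C1C(C)=CC[C@H](C(C)=C)[C@@]1(C)/C=C\C(=O)OCC | intermediate
6 | ethyl (2Z)-3-[(1R,6S)-6-(2-hydroxypropan-2-yl)-1,3-dimethyl-2-oxocyclohex-3-en-1-yl]prop-2-enoate | O=C1C(C)=CC[C@H](C(C)(C)O)[C@@]1(C)/C=C\C(=O)OCC | intermediate
7 | ethyl 3-[(1R,3R,6S)-6-(2-hydroxypropan-2-yl)-1,3-dimethyl-2-oxocyclohexyl]propanoate (ring methyls cis) | O=C1[C@H](C)CC[C@H](C(C)(C)O)[C@@]1(C)CCC(=O)OCC | intermediate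
8 | ethyl 3-[(1R,3R,6S)-6-(2-hydroxypropan-2-yl)-1,3-dimethyl-2-methylidenecyclohexyl]propanoate | C=C1[C@H](C)CC[C@H](C(C)(C)O)[C@@]1(C)CCC(=O)OCC | intermediate
9 | atraric acid, methyl 2,4-dihydroxy-3,6-dimethylbenzoate | COC(=O)c1c(C)cc(O)c(C)c1O | starting material
10 | methyl (2S,2'R,3'S,6'R)-2'-(3-ethoxy-3-oxopropyl)-6-hydroxy-3'-(2-hydroxypropan-2-yl)-2',4,6',7-tetramethyl-3H-spiro[1-benzofuran-2,1'-cyclohexane]-5-carboxylate | COC(=O)c1c(C)c2c(c(C)c1O)O[C@@]1(C2)[C@H](C)CC[C@H](C(C)(C)O)[C@@]1(C)CCC(=O)OCC | intermediate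
11 | methyl (2S,2'R,3'S,6'R)-2'-(3-ethoxy-3-oxopropyl)-3'-(2-hydroxypropan-2-yl)-3a-(iodomethyl)-2',4,6',7-tetramethyl-6-oxo-3a,6-dihydro-3H-spiro[1-benzofuran-2,1'-cyclohexane]-5-carboxylate (both C-3a epimers) | COC(=O)C1=C(C)C2(CI)C[C@]3(OC2=C(C)C1=O)[C@H](C)CC[C@H](C(C)(C)O)[C@@]3(C)CCC(=O)OCC | intermediate
12 | methyl (2S,2'R,3'S,6'R)-2'-(3-ethoxy-3-oxopropyl)-3'-(2-hydroxypropan-2-yl)-2',5,6',8-tetramethyl-7-oxo-3,7-dihydrospiro[cyclohepta[b]furan-2,1'-cyclohexane]-6-carboxylate | COC(=O)c1c(C)cc2c(c(C)c1=O)O[C@@]1(C2)[C@H](C)CC[C@H](C(C)(C)O)[C@@]1(C)CCC(=O)OCC | intermediate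
13 | CNP0448476.4, 3-[(2S,2'R,3'S,6'R)-3'-(2-hydroxypropan-2-yl)-6-(methoxycarbonyl)-2',5,6',8-tetramethyl-7-oxo-3,7-dihydrospiro[cyclohepta[b]furan-2,1'-cyclohexan]-2'-yl]propanoic acid | COC(=O)c1c(C)cc2c(c(C)c1=O)O[C@@]1(C2)[C@H](C)CC[C@H](C(C)(C)O)[C@@]1(C)CCC(=O)O | target

**Step count and risks**
Total steps: 8. Longest linear sequence: 8 (from 1; 9 is used as bought).

Three steps most likely to fail:

Step 7 (the new photochemical ring expansion). The radical coupling could occur at an ortho carbon of the phenoxyl radical instead of the para carbon, and the tropone product may itself be light-sensitive. The fallback uses known chemistry and sets out from 10. Dichlorocarbene (CHCl3, 50% aq. NaOH, BnEt3NCl, 0 °C; abnormal Reimer–Tiemann reaction at the substituted para position) gives the 3a-(dichloromethyl) cross-conjugated dienone F1. Bu3SnH with AIBN in benzene at 80 °C then brings about the known tin-hydride radical ring expansion with loss of chlorine, and the route is rejoined at 12.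

Step 6 (anodic [3+2] union). Phenol 9 carries an ester and is harder to oxidise than the usual electron-rich phenols, and the tertiary cation could be trapped by the side-chain hydroxyl instead. The fallback sets out from 8 and 9 and replaces the oxidative cycloaddition by cross-coupling and acid cyclisation. Iodination of 9 (NIS, MeCN) gives methyl 2,4-dihydroxy-5-iodo-3,6-dimethylbenzoate F2. A Heck reaction of F2 with 8 (Pd(OAc)2, P(o-tol)3, Et3N, DMF, 100 °C) gives the aryl-substituted exocyclic alkene F3. Catalytic TfOH in CH2Cl2 at 0 °C protonates the benzylic alkene carbon, and the ortho oxygen closes onto the tertiary cation from the face anti to the methyls; the route is rejoined at 10.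

Step 4 (C-8 configuration). Hydrogen may add to the wrong enone face, or the less stable ketone 7 may epimerise before step 5. The fallback sets out from 6 and sets C-8 only after the spiro centre exists, where it can no longer epimerise. Lombardo methylenation of enone 6 (Zn, CH2Br2, TiCl4) gives the conjugated exocyclic diene F4. The anodic annulation of F4 with 9, under the conditions of step 6, gives the spiro-dihydrobenzofuran with the ring alkene and the enoate still in place F5. Hydrogenation (H2, PtO2, EtOAc) from the ether-oxygen face, opposite the C-10 methyl and C-11, saturates both C=C bonds, and the route is rejoined at 10.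

**Further compounds**
F1 | step 7 | methyl (2S,2'R,3'S,6'R)-3a-(dichloromethyl)-2'-(3-ethoxy-3-oxopropyl)-3'-(2-hydroxypropan-2-yl)-2',4,6',7-tetramethyl-6-oxo-3a,6-dihydro-3H-spiro[1-benzofuran-2,1'-cyclohexane]-5-carboxylate (C-3a epimers) | COC(=O)C1=C(C)C2(C(Cl)Cl)C[C@]3(OC2=C(C)C1=O)[C@H](C)CC[C@H](C(C)(C)O)[C@@]3(C)CCC(=O)OCC
F2 | step 6 | methyl 2,4-dihydroxy-5-iodo-3,6-dimethylbenzoate | COC(=O)c1c(C)c(I)c(O)c(C)c1O
F3 | step 6 | methyl 3-{[(2R,3S,6R)-2-(3-ethoxy-3-oxopropyl)-3-(2-hydroxypropan-2-yl)-2,6-dimethylcyclohexylidene]methyl}-4,6-dihydroxy-2,5-dimethylbenzoate (alkene geometry not fixed) | COC(=O)c1c(C)c(C=C2[C@H](C)CC[C@H](C(C)(C)O)[C@@]2(C)CCC(=O)OCC)c(O)c(C)c1O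
F4 | step 4 | ethyl (2Z)-3-[(1R,6S)-6-(2-hydroxypropan-2-yl)-1,3-dimethyl-2-methylidenecyclohex-3-en-1-yl]prop-2-enoate | C=C1C(C)=CC[C@H](C(C)(C)O)[C@@]1(C)/C=C\C(=O)OCC
F5 | step 4 | methyl (2S,2'R,3'S)-2'-[(1Z)-3-ethoxy-3-oxoprop-1-en-1-yl]-6-hydroxy-3'-(2-hydroxypropan-2-yl)-2',4,6',7-tetramethyl-3H-spiro[1-benzofuran-2,1'-cyclohex-5'-ene]-5-carboxylate | COC(=O)c1c(C)c2c(c(C)c1O)O[C@@]1(C2)C(C)=CC[C@H](C(C)(C)O)[C@@]1(C)/C=C\C(=O)OCC
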